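## Structural features

The target 22 is an unsymmetrical biflavonol: two 3-hydroxy-2-arylchromen-4-one units whose rings B are joined C4'–O–C4' by one diaryl ether oxygen. One half is a 3,5-dihydroxy-7-methoxychromone whose ring B has a free 3'-hydroxyl. The other half is a 3,5,7-trihydroxychromone whose ring B has a 3'-methoxy group. The halves therefore differ only in which ring A oxygen and which ring B oxygen is methylated.

There is no stereocentre, so the problem is purely regiochemical. The free phenols, the two 3-hydroxy-4-pyranone enols and the 5-hydroxy-4-keto chelates are air-sensitive under base, so all phenols are carried as benzyl ethers to the last step. Among the intermediates, the electron-rich aryloxyfuran and the benzylic dioxolane are acid-labile.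

The real difficulties are three:
- the diaryl ether lies between two rings that each carry an ortho oxygen;
- the two one-carbon handles on rings B must stay distinguishable so that two different rings A can be attached in turn;
- the C3 hydroxyls must be introduced in a 5-oxygenated series, where alkaline peroxide cyclization of 6'-alkoxychalcones tends to give aurones.

The key step uses ring B of the 5,7-dihydroxy half. Its vicinal oxygens at C3' and C4' correspond to the ring oxygen and the C3 aryloxy group of a 3-aryloxyfuran. Furan C2–C5 become C3'–C6', and the two alkyne carbons of a propiolate become C1' and C2'. The ring is thus grown around an existing C4'–O–aryl bond.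

## Logic of the disconnections

**22 to 21.** The four benzylic O–C bonds (O5 and O3' of the 7-methoxy half, O5 and O7 of the other half) are cut. Every earlier intermediate then has masked phenols, and only the chelated or enolic hydroxyls are free. The forward step must cleave four benzyl ethers without reducing the enolic C2=C3 bonds or the diaryl ether.

**21 to 19 (through 20).** The two C3–O bonds are cut. Postponing C3 oxygenation lets both rings C be closed by a non-peroxidic oxidative cyclization, which avoids the aurone pathway of 6'-alkoxy enones. The precursor is a plain biflavone. The forward step must transfer oxygen twice to vinylogous-ester double bonds in the presence of benzyl ethers and electron-rich rings, and then isomerize each epoxide to the enol.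

**19 to 18.** Both O1–C2 bonds are cut, opening the two pyranone rings to two 2'-hydroxy enones. This reduces the heterocycles to acyclic aldol products. The forward step must perform oxa-Michael closure and dehydrogenation on both enones in one flask without loss of the peri benzyl ethers.

**18 to 15 and 17.** The Cα=Cβ bond of the enone of the 7-methoxy half (the future C3–C2 bond) is cut. This brings in the methylated ring A as a separate ketone and makes the route convergent. The aldol condensation must leave the enone already present untouched, with no retro-aldol exchange and no Michael addition. 17 goes back to 16 by cutting one O–benzyl bond, and 16 goes back to 12 by cutting the O–methyl bond. Both rely on the para hydroxyl being more acidic and unchelated, and on one ortho hydroxyl staying hydrogen-bonded.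

**15 to 11 and 13 (through 14).** The Cα=Cβ bond of the enone of the 5,7-dihydroxy half is cut and the free formyl group is re-masked as the dioxolane. The two formyl groups on rings B must be used one after the other, so one is free and one is an acetal. The condensation must spare the acetal, and the acid release must not cyclize the enone. 13 goes back to 12 by cutting two O–benzyl bonds.

**11 to 10 to 9 to 8.** These are oxidation-level changes at C1' (formyl from ester through the alcohol) and cleavage of the C3' O–methyl bond. They are needed because the key step delivers an ester and a phenol. Hydride reduction, benzylic oxidation and methylation must tolerate the acetal, the benzyl ether and the diaryl ether.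

**8 to 5 and 6 (through 7).** The C2'–C3' and C1'–C6' bonds of the guaiacyl ring are cut. The diaryl ether is then not made by coupling two ortho-oxygenated arenes. The C3' oxygen and the C1' carbon arrive in the correct positions by construction. The precursors are a furyl aryl ether and a three-carbon alkyne ester. The forward step must control both the orientation of the cycloaddition and the direction of bridge opening, and must spare the acetal.

**5 to 3 and 4.** The furan C3–O bond is cut. The forward step is a copper-catalysed coupling of an electron-rich phenol with a volatile heteroaryl bromide. The acetal keeps the phenol electron-rich and is stable to base.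

**3 to 2 to 1.** The acetal C–O bonds and the O3–benzyl bond are cut. The benzylation must take place at the oxygen meta to the formyl group, not at the more acidic para oxygen.

## Other disconnections considered

**Alternative 1:** Carbene, alcohol and aldehyde three-component assembly.
- **Cut:** the C2–C3 and C3–O bonds of ring C of the 5,7-dihydroxy half.
- **Forward key step:** Rh2(OAc)4 converts diazoketone A2 into a rhodium carbene. Benzyl alcohol A4 adds to give an oxonium ylide, which is trapped by diaryl ether aldehyde A3 in an aldol-type addition before the 1,2-proton shift. The product is the α-benzyloxy-β-hydroxy ketone A1 as a diastereomer mixture. Oxidation to the 1,3-diketone, removal of the methoxymethyl group and cyclodehydration would follow.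
- **In its favour:** C3 arrives already oxygenated and protected, so no late C3 hydroxylation is needed. On this point it is better than the chosen plan, which spends step 14 on it. No chalcone is involved, so the aurone question does not arise. The two new stereocentres are irrelevant.
- **Against it here:** ylide trapping is best established for aryl diazoacetates and activated electrophiles. With an acceptor-only, doubly ortho-substituted diazoketone and the electron-rich, weakly electrophilic formyl group of A3, simple O–H insertion is the likely main pathway. A2 needs an orthogonally protected, hindered aroyl unit and a hazardous diazoalkane acylation.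
- **Comparison:** A3 would come from an ordinary diaryl ether coupling of two simple ring B units, which is shorter than steps 1 to 7; here the alternative is the better. It does nothing for the second chromone, and its oxidation and cyclization steps roughly offset the saved hydroxylation, so overall step economy is about equal. Mechanistically, the chosen step has built-in orbital control of regiochemistry. Alternative 1 depends on a kinetic competition between proton shift and aldol trapping.

**Alternative 2:** Coumalate cycloaddition.
- **Cut:** the C2'–C3' and C4'–C5' bonds of the catechol-type ring B of the 7-methoxy half.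
- **Forward key step:** methyl coumalate A6 and aryloxyethynylboronate A7 undergo [4+2] addition, and the bridged lactone aromatizes by decarboxylation to boronate A5. Its C–B bond would be oxidized to the 3'-hydroxyl.
- **In its favour:** the arene is again built around a pre-formed aryl–oxygen bond. The conditions are neutral and thermal, which suits the dioxolane better than a Lewis acid; on this point the alternative is better. The methyl ether comes with the guaiacyl acetal, so no methylation is needed (equal or slightly better). Boron is a clean latent hydroxyl.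
- **Against it here:** A7 is a boron-substituted aryl ynol ether. It is not a shelf compound and needs low-temperature acetylide chemistry. It is thermally labile, whereas pyranone cycloadditions usually need strong heating. The regiochemistry rests on the boron-bearing alkyne carbon attacking C6 of A6; this is polarity-matched but is not enforced by a strong donor.
- **Comparison:** A5 is a ring-swapped analogue of 8 (ester on the catechol ring, acetal on the guaiacyl ring), so the downstream chemistry would be nearly identical with the rings A attached in the opposite order. The chosen plan uses a commercial alkyne and one catalytic coupling to reach its diene. Alternative 2 needs several steps to A7, plus oxidation and benzylation after A5, so it is somewhat longer. Aromatization is irreversible in both.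

**Alternative 3:** Ring A grown last on a pyranone derived from kojic acid A10.
- **Cut:** the C4a–C5 bond of ring A of the 5,7-dihydroxy half.
- **Forward key step:** Mg(OMe)2 chelates the β,δ-diketo ester chain of A9. Pyranone C3 attacks the ester in a Claisen-type closure, and tautomerization gives the resorcinol ring of A8.
- **In its favour:** ring C comes with its C3 oxygen in place and the new ring A needs no protecting groups. On both points it is better than the chosen plan. The closure mimics polyketide aromatization.
- **Against it here:** the key step builds a ring that is commercially available as a phloroglucinol ketone. A9 needs a C–C arylation at pyranone C6 and a dianion chain extension, both on a large intermediate that already holds the other flavonol. Competing aldol closure onto the pyranone carbonyl and methoxide opening of the pyranone are plausible.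
- **Comparison:** the chosen plan buys both rings A and spends its ring-forming step on the diaryl ether region, where the difficulty lies. Alternative 3 is more linear and longer, although it is the equal of the chosen plan in avoiding the aurone problem for its half.

Key step: step 4

Remark on the chemistry: the target has no stereocentre. The E geometry of the enones and the configurations of the transient adducts 7 and 20 are erased later, so no stereocontrol is required.

## Route

Step 1
Reactants: 1 3,4-dihydroxybenzaldehyde
Product: 2 3-benzyloxy-4-hydroxybenzaldehyde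
Conditions: NaH (2.2 equiv), DMSO, 20 °C; BnBr (1.0 equiv), 20 °C; aq. HCl
Reagents that add atoms: benzyl bromide, BrCc1ccccc1
Why: Williamson etherification of the catechol dianion; the 4-oxide is delocalized into the formyl group (vinylogous carboxylate), so the more basic 3-oxide is the nucleophile and one equivalent of halide should give the 3-O-benzyl ether.

Step 2
Reactants: 2 3-benzyloxy-4-hydroxybenzaldehyde
Product: 3 2-benzyloxy-4-(1,3-dioxolan-2-yl)phenol
Conditions: ethylene glycol (5 equiv), p-TsOH (cat.), toluene, reflux with azeotropic removal of water; Et3N quench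
Reagents that add atoms: ethylene glycol, OCCO
Why: Acid-catalysed acetalization driven by water removal, as used for other 4-hydroxy-3-alkoxybenzaldehydes; the basic quench protects the acid-labile para-hydroxy acetal.

Step 3
Reactants: 3 2-benzyloxy-4-(1,3-dioxolan-2-yl)phenol; 4 3-bromofuran
Product: 5 3-[2-benzyloxy-4-(1,3-dioxolan-2-yl)phenoxy]furan
Conditions: CuI (10 mol%), picolinic acid (20 mol%), K3PO4 (2 equiv), 4 (2 equiv), DMSO, 90 °C, sealed vessel
Reagents that add atoms: none
Why: Ullmann-type C–O coupling; the picolinate-ligated monovalent copper phenoxide inserts into the C3–Br bond of the furan and reductive elimination forms the aryl furyl ether, while the acetal is inert to base and keeps the phenol electron-rich.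

Step 4
Reactants: 5 3-[2-benzyloxy-4-(1,3-dioxolan-2-yl)phenoxy]furan; 6 ethyl propiolate
Product: 8 ethyl 4-[2-benzyloxy-4-(1,3-dioxolan-2-yl)phenoxy]-3-hydroxybenzoate, via oxanorbornadiene cycloadduct 7 (not isolated)
Conditions: ZnI2 (anhydrous, 0.5 equiv), 6 (3 equiv), 4 Å molecular sieves, CH2Cl2, 0 °C to rt; aq. NaHCO3
Reagents that add atoms: none
Why: ZnI2 binds the ester carbonyl of 6 and lowers its LUMO, and the enol-ether diene of 5 adds across the alkyne in an asynchronous normal-demand [4+2] cycloaddition; this is the Lewis-acid-promoted furan–alkynoate Diels–Alder reaction known for 3-alkoxyfurans. Furan C2, the β-carbon of the aryloxy enol ether and the most nucleophilic terminus, bonds to the unsubstituted alkyne carbon, and furan C5 bonds to the ester-bearing carbon. The carbocycle thus closes in the [4+2] mode with formation of the C2'–C3' and C1'–C6' bonds, giving 7-oxanorbornadiene 7. Zinc then assists heterolysis of the bridge C–O bond at the former furan C5, because only this cleavage gives a cyclohexadienyl cation whose charge rests on the aryloxy-bearing carbon as an oxocarbenium ion; cleavage at the other bridgehead would place the charge beside the ester. Loss of the proton from the carbon that keeps the oxygen aromatizes the ring to phenol 8, with the hydroxyl ortho to the aryloxy group and meta to the ester. The two bridgehead stereocentres of 7 form as a racemate and vanish on aromatization, so no stereocentre remains. The step needs orientational selectivity in the cycloaddition and directional selectivity in the bridge opening, and both are set by the aryloxy donor at furan C3. Sub-stoichiometric anhydrous ZnI2, sieves, low temperature and a bicarbonate quench are chosen to disfavour conjugate hydroarylation at furan C2 and ionization of the benzylic dioxolane.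

Step 5
Reactants: 8 ethyl 4-[2-benzyloxy-4-(1,3-dioxolan-2-yl)phenoxy]-3-hydroxybenzoate
Product: 9 ethyl 4-[2-benzyloxy-4-(1,3-dioxolan-2-yl)phenoxy]-3-methoxybenzoate
Conditions: MeI (1.5 equiv), K2CO3 (2 equiv), DMF, rt
Reagents that add atoms: methyl iodide, CI
Why: Williamson methylation of the only free phenol; ester, acetal and benzyl ether are inert to carbonate.

Step 6
Reactants: 9 ethyl 4-[2-benzyloxy-4-(1,3-dioxolan-2-yl)phenoxy]-3-methoxybenzoate
Product: 10 {4-[2-benzyloxy-4-(1,3-dioxolan-2-yl)phenoxy]-3-methoxyphenyl}methanol
Conditions: LiAlH4 (1.0 equiv), THF, 0 °C; aq. NaOH work-up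
Reagents that add atoms: none
Why: Hydride reduction of the aryl ester to the benzylic alcohol; acetals and aryl or benzyl ethers do not react with LiAlH4, and the basic work-up spares the dioxolane.

Step 7
Reactants: 10 {4-[2-benzyloxy-4-(1,3-dioxolan-2-yl)phenoxy]-3-methoxyphenyl}methanol
Product: 11 4-[2-benzyloxy-4-(1,3-dioxolan-2-yl)phenoxy]-3-methoxybenzaldehyde
Conditions: MnO2 (activated, 10 equiv), CH2Cl2, rt
Reagents that add atoms: none
Why: Selective heterogeneous oxidation of a benzylic alcohol to the aldehyde under neutral conditions, with no over-oxidation and no risk to the acetal.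

Step 8
Reactants: 12 2',4',6'-trihydroxyacetophenone
Product: 13 1-[2,4-bis(benzyloxy)-6-hydroxyphenyl]ethanone
Conditions: BnBr (2.1 equiv), K2CO3 (2.2 equiv), DMF, 60 °C
Reagents that add atoms: benzyl bromide, BrCc1ccccc1
Why: Williamson benzylation stops at the dibenzyl stage because the remaining ortho hydroxyl is locked in a hydrogen bond to the acetyl carbonyl.

Step 9
Reactants: 11 4-[2-benzyloxy-4-(1,3-dioxolan-2-yl)phenoxy]-3-methoxybenzaldehyde; 13 1-[2,4-bis(benzyloxy)-6-hydroxyphenyl]ethanone
Product: 15 3-benzyloxy-4-{4-[(E)-3-(2,4-bis(benzyloxy)-6-hydroxyphenyl)-3-oxoprop-1-enyl]-2-methoxyphenoxy}benzaldehyde, via dioxolane chalcone 14 (not isolated)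
Conditions: KOH (50% aq.), EtOH/THF, rt; then 2 M HCl to pH 1, THF, rt
Reagents that add atoms: water, O
Why: Claisen–Schmidt aldol condensation gives the E-enone under thermodynamic control while the acetal is stable to base; acidification then hydrolyses the para-aryloxy-activated dioxolane at room temperature, conditions too mild to cyclize the 2'-hydroxy enone.

Step 10
Reactants: 12 2',4',6'-trihydroxyacetophenone
Product: 16 1-(2,6-dihydroxy-4-methoxyphenyl)ethanone
Conditions: Me2SO4 (1.0 equiv), K2CO3 (1.0 equiv), acetone, reflux
Reagents that add atoms: dimethyl sulfate, COS(=O)(=O)OC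
Why: Williamson methylation at the para hydroxyl, which is the most acidic and the only one not hydrogen-bonded to the carbonyl.

Step 11
Reactants: 16 1-(2,6-dihydroxy-4-methoxyphenyl)ethanone
Product: 17 1-(2-benzyloxy-6-hydroxy-4-methoxyphenyl)ethanone
Conditions: BnBr (1.05 equiv), K2CO3 (1.1 equiv), acetone, reflux
Reagents that add atoms: benzyl bromide, BrCc1ccccc1
Why: Only one of the two equivalent ortho hydroxyls can be chelated at a time, so one is alkylated readily and the survivor is then deactivated by the hydrogen bond; Williamson etherification.

Step 12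
Reactants: 15 3-benzyloxy-4-{4-[(E)-3-(2,4-bis(benzyloxy)-6-hydroxyphenyl)-3-oxoprop-1-enyl]-2-methoxyphenoxy}benzaldehyde; 17 1-(2-benzyloxy-6-hydroxy-4-methoxyphenyl)ethanone
Product: 18 (E)-1-[2,4-bis(benzyloxy)-6-hydroxyphenyl]-3-[4-(2-benzyloxy-4-{(E)-3-(2-benzyloxy-6-hydroxy-4-methoxyphenyl)-3-oxoprop-1-enyl}phenoxy)-3-methoxyphenyl]prop-2-en-1-one
Conditions: KOH (50% aq.), EtOH/THF, rt; aq. HCl to pH 4, 0 °C
Reagents that add atoms: none
Why: Second Claisen–Schmidt condensation at the free formyl group; the enone already present exists as its 2'-phenolate under these conditions, which lowers its electrophilicity toward Michael addition and hydroxide-induced retro-aldol cleavage.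

Step 13
Reactants: 18 bis-chalcone from step 12
Product: 19 5,7-bis(benzyloxy)-2-{4-[2-benzyloxy-4-(5-benzyloxy-7-methoxy-4-oxo-4H-chromen-2-yl)phenoxy]-3-methoxyphenyl}-4H-chromen-4-one
Conditions: I2 (0.2 equiv), DMSO, 130 °C
Reagents that add atoms: none
Why: Iodine-catalysed oxidative cyclization of 2'-hydroxychalcones, as used to close both rings of bichalcones; each enone undergoes oxa-Michael closure, α-iodination and loss of HI, which DMSO re-oxidizes to I2, and since no epoxide is involved the 6'-alkoxy groups cannot divert the reaction to aurones.

Step 14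
Reactants: 19 biflavone from step 13
Product: 21 5,7-bis(benzyloxy)-2-{4-[2-benzyloxy-4-(5-benzyloxy-3-hydroxy-7-methoxy-4-oxo-4H-chromen-2-yl)phenoxy]-3-methoxyphenyl}-3-hydroxy-4H-chromen-4-one, via bis-epoxide 20 (not isolated)
Conditions: dimethyldioxirane (acetone solution, 6 equiv), CH2Cl2, 0 °C to rt; then p-TsOH (cat.), CH2Cl2, rt
Reagents that add atoms: dimethyldioxirane, CC1(C)OO1
Why: Dioxirane epoxidation of the flavone C2=C3 bonds followed by acid-catalysed opening of each oxirane at C2 (oxocarbenium stabilized by O1 and the aryl group) and loss of H3 gives the 3-hydroxyflavone enols, a known flavone-to-flavonol conversion that tolerates benzyl ethers at low temperature.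

Step 15
Reactants: 21 tetra-O-benzyl biflavonol from step 14
Product: 22 2-{4-[4-(3,5-dihydroxy-7-methoxy-4-oxo-4H-chromen-2-yl)-2-hydroxyphenoxy]-3-methoxyphenyl}-3,5,7-trihydroxy-4H-chromen-4-one
Conditions: H2 (1 atm), 10% Pd/C, THF/MeOH, rt
Reagents that add atoms: none
Why: Hydrogenolysis of the four benzylic C–O bonds; the enolic, tetrasubstituted C2=C3 bonds, the methyl ethers and the diaryl ether should not be reduced under these mild conditions.

## Compound list

1 | 3,4-dihydroxybenzaldehyde | O=Cc1ccc(O)c(O)c1 | starting material
2 | 3-benzyloxy-4-hydroxybenzaldehyde | O=Cc1ccc(O)c(OCc2ccccc2)c1 | intermediate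
3 | 2-benzyloxy-4-(1,3-dioxolan-2-yl)phenol | Oc1ccc(C2OCCO2)cc1OCc1ccccc1 | intermediate
4 | 3-bromofuran | Brc1ccoc1 | starting material
5 | 3-[2-benzyloxy-4-(1,3-dioxolan-2-yl)phenoxy]furan | c1cc(Oc2ccc(C3OCCO3)cc2OCc2ccccc2)co1 | intermediate
6 | ethyl propiolate | C#CC(=O)OCC | starting material
7 | ethyl 5-[2-benzyloxy-4-(1,3-dioxolan-2-yl)phenoxy]-7-oxabicyclo[2.2.1]hepta-2,5-diene-2-carboxylate (racemic, formed in the flask, not isolated) | CCOC(=O)C1=CC2OC1C=C2Oc1ccc(C2OCCO2)cc1OCc1ccccc1 | intermediate
8 | ethyl 4-[2-benzyloxy-4-(1,3-dioxolan-2-yl)phenoxy]-3-hydroxybenzoate | CCOC(=O)c1ccc(Oc2ccc(C3OCCO3)cc2OCc2ccccc2)c(O)c1 | intermediate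
9 | ethyl 4-[2-benzyloxy-4-(1,3-dioxolan-2-yl)phenoxy]-3-methoxybenzoate | CCOC(=O)c1ccc(Oc2ccc(C3OCCO3)cc2OCc2ccccc2)c(OC)c1 | intermediate
10 | {4-[2-benzyloxy-4-(1,3-dioxolan-2-yl)phenoxy]-3-methoxyphenyl}methanol | OCc1ccc(Oc2ccc(C3OCCO3)cc2OCc2ccccc2)c(OC)c1 | intermediate
11 | 4-[2-benzyloxy-4-(1,3-dioxolan-2-yl)phenoxy]-3-methoxybenzaldehyde | O=Cc1ccc(Oc2ccc(C3OCCO3)cc2OCc2ccccc2)c(OC)c1 | intermediate
12 | 2',4',6'-trihydroxyacetophenone | CC(=O)c1c(O)cc(O)cc1O | starting material
13 | 1-[2,4-bis(benzyloxy)-6-hydroxyphenyl]ethanone | CC(=O)c1c(O)cc(OCc2ccccc2)cc1OCc1ccccc1 | intermediate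
14 | (E)-1-[2,4-bis(benzyloxy)-6-hydroxyphenyl]-3-{4-[2-benzyloxy-4-(1,3-dioxolan-2-yl)phenoxy]-3-methoxyphenyl}prop-2-en-1-one (formed in the flask, not isolated) | COc1cc(/C=C/C(=O)c2c(O)cc(OCc3ccccc3)cc2OCc2ccccc2)ccc1Oc1ccc(C2OCCO2)cc1OCc1ccccc1 | intermediate
15 | 3-benzyloxy-4-{4-[(E)-3-(2,4-bis(benzyloxy)-6-hydroxyphenyl)-3-oxoprop-1-enyl]-2-methoxyphenoxy}benzaldehyde | COc1cc(/C=C/C(=O)c2c(O)cc(OCc3ccccc3)cc2OCc2ccccc2)ccc1Oc1ccc(C=O)cc1OCc1ccccc1 | intermediate
16 | 1-(2,6-dihydroxy-4-methoxyphenyl)ethanone | CC(=O)c1c(O)cc(OC)cc1O | intermediate
17 | 1-(2-benzyloxy-6-hydroxy-4-methoxyphenyl)ethanone | CC(=O)c1c(O)cc(OC)cc1OCc1ccccc1 | intermediate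
18 | (E)-1-[2,4-bis(benzyloxy)-6-hydroxyphenyl]-3-[4-(2-benzyloxy-4-{(E)-3-(2-benzyloxy-6-hydroxy-4-methoxyphenyl)-3-oxoprop-1-enyl}phenoxy)-3-methoxyphenyl]prop-2-en-1-one | COc1cc(/C=C/C(=O)c2c(O)cc(OCc3ccccc3)cc2OCc2ccccc2)ccc1Oc1ccc(/C=C/C(=O)c2c(O)cc(OC)cc2OCc2ccccc2)cc1OCc1ccccc1 | intermediate
19 | 5,7-bis(benzyloxy)-2-{4-[2-benzyloxy-4-(5-benzyloxy-7-methoxy-4-oxo-4H-chromen-2-yl)phenoxy]-3-methoxyphenyl}-4H-chromen-4-one | COc1cc(-c2cc(=O)c3c(OCc4ccccc4)cc(OCc4ccccc4)cc3o2)ccc1Oc1ccc(-c2cc(=O)c3c(OCc4ccccc4)cc(OC)cc3o2)cc1OCc1ccccc1 | intermediate
20 | bis(2,3-epoxide) of 19, each C2=C3 bond converted into a cis-fused oxirane (mixture of racemic diastereomers, formed in the flask, not isolated) | COc1cc(C23Oc4cc(OCc5ccccc5)cc(OCc5ccccc5)c4C(=O)C2O3)ccc1Oc1ccc(C23Oc4cc(OC)cc(OCc5ccccc5)c4C(=O)C2O3)cc1OCc1ccccc1 | intermediate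
21 | 5,7-bis(benzyloxy)-2-{4-[2-benzyloxy-4-(5-benzyloxy-3-hydroxy-7-methoxy-4-oxo-4H-chromen-2-yl)phenoxy]-3-methoxyphenyl}-3-hydroxy-4H-chromen-4-one | COc1cc(-c2oc3cc(OCc4ccccc4)cc(OCc4ccccc4)c3c(=O)c2O)ccc1Oc1ccc(-c2oc3cc(OC)cc(OCc4ccccc4)c3c(=O)c2O)cc1OCc1ccccc1 | intermediate
22 | 2-{4-[4-(3,5-dihydroxy-7-methoxy-4-oxo-4H-chromen-2-yl)-2-hydroxyphenoxy]-3-methoxyphenyl}-3,5,7-trihydroxy-4H-chromen-4-one (CNP0190193.0) | COc1cc(O)c2c(=O)c(O)c(-c3ccc(Oc4ccc(-c5oc6cc(O)cc(O)c6c(=O)c5O)cc4OC)c(O)c3)oc2c1 | target

## Step count and least certain steps

Total step count: 15. Longest linear sequence: 12 steps (steps 1 to 7, 9, 12, 13, 14 and 15).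

**Step 4 (key step).** Three processes could compete with the intended cycloaddition and opening:
- conjugate hydroarylation of the zinc-activated alkyne by furan C2 without ring closure;
- Lewis-acid ionization of the benzylic acetal followed by alkylation of the electron-rich furan or oligomerization;
- acid-induced degradation of the enol-ether furan.

The fallback gives up ring construction and makes the diaryl ether bond directly. It sets out from 3, which would be heated with commercial 4-fluoro-3-methoxybenzaldehyde and K2CO3 in DMF at about 120 °C (nucleophilic aromatic substitution para to the formyl group). It comes back to the route at 11, bypassing steps 3 to 7, and makes no new compound.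

**Step 3.** Possible problems are slow oxidative addition of the electron-rich heteroaryl bromide to monovalent copper, loss of the volatile bromide, and thermal degradation of the aryloxyfuran. The fallback reverses the roles of the partners in an oxidative Chan–Lam coupling. It sets out from 3, which would be coupled with commercial furan-3-ylboronic acid using Cu(OAc)2 (divalent copper), pyridine, molecular sieves and air in CH2Cl2 at room temperature. It comes back at 5 and makes no new compound.

**Step 2.** Possible problems are incomplete acetalization (the para hydroxyl lowers the electrophilicity of the formyl group), reversion of the para-hydroxy acetal on work-up or on silica, and carry-over of any regioisomeric benzylation from step 1. The fallback is a protecting-group detour that acetalizes a phenol ether and also fixes the benzylation site. It sets out from 1 and comes back at 3: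
- selective 4-O-allylation (allyl bromide, NaHCO3, NaI, DMF) to 4-allyloxy-3-hydroxybenzaldehyde F1;
- benzylation (BnBr, K2CO3, DMF) to 4-allyloxy-3-benzyloxybenzaldehyde F2;
- acetalization (ethylene glycol, p-TsOH, toluene, reflux) to 2-(4-allyloxy-3-benzyloxyphenyl)-1,3-dioxolane F3;
- deallylation with Pd(PPh3)4 (zerovalent palladium) and morpholine in THF, giving 3.

**Step 12.** Possible problems are hydroxide-induced retro-aldol cleavage of the first enone with exchange of the ring A ketones, Michael addition of the enolate of 17 to that enone, and sluggish condensation of the bis-phenolate. The fallback closes the first chromone before the second condensation. It sets out from 15 and comes back at 19: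
- I2 (cat.) in DMSO at 130 °C gives 3-benzyloxy-4-{4-[5,7-bis(benzyloxy)-4-oxo-4H-chromen-2-yl]-2-methoxyphenoxy}benzaldehyde F4;
- condensation of F4 with 17 under mild conditions (Ba(OH)2, MeOH/THF, rt) gives 5,7-bis(benzyloxy)-2-[4-(2-benzyloxy-4-{(E)-3-(2-benzyloxy-6-hydroxy-4-methoxyphenyl)-3-oxoprop-1-enyl}phenoxy)-3-methoxyphenyl]-4H-chromen-4-one F5;
- a second I2/DMSO cyclization of F5 gives 19.

**Step 14.** Possible problems are incomplete epoxidation of the second chromone, slow benzylic C–H oxidation of the benzyl ethers by excess dioxirane, and alternative rearrangement of the epoxides. The fallback replaces electrophilic oxygen transfer by anionic C3 functionalization. It sets out from 19 and comes back at 21. Double deprotonation at C3 with LDA in THF at −78 °C and trapping with B(OMe)3 would give the 3,3'-bis(dimethoxyboryl) derivative of 19 F6. Oxidation in the same flask with H2O2/AcOH would give 21.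

## Further compounds

F0 | step 4 | none | none
F0 | step 3 | none | none
F1 | step 2 | 4-allyloxy-3-hydroxybenzaldehyde | C=CCOc1ccc(C=O)cc1O
F2 | step 2 | 4-allyloxy-3-benzyloxybenzaldehyde | C=CCOc1ccc(C=O)cc1OCc1ccccc1
F3 | step 2 | 2-(4-allyloxy-3-benzyloxyphenyl)-1,3-dioxolane | C=CCOc1ccc(C2OCCO2)cc1OCc1ccccc1
F4 | step 12 | 3-benzyloxy-4-{4-[5,7-bis(benzyloxy)-4-oxo-4H-chromen-2-yl]-2-methoxyphenoxy}benzaldehyde | COc1cc(-c2cc(=O)c3c(OCc4ccccc4)cc(OCc4ccccc4)cc3o2)ccc1Oc1ccc(C=O)cc1OCc1ccccc1
F5 | step 12 | 5,7-bis(benzyloxy)-2-[4-(2-benzyloxy-4-{(E)-3-(2-benzyloxy-6-hydroxy-4-methoxyphenyl)-3-oxoprop-1-enyl}phenoxy)-3-methoxyphenyl]-4H-chromen-4-one | COc1cc(-c2cc(=O)c3c(OCc4ccccc4)cc(OCc4ccccc4)cc3o2)ccc1Oc1ccc(/C=C/C(=O)c2c(O)cc(OC)cc2OCc2ccccc2)cc1OCc1ccccc1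
F6 | step 14 | 3,3'-bis(dimethoxyboryl) derivative of 19 | COc1cc(-c2oc3cc(OCc4ccccc4)cc(OCc4ccccc4)c3c(=O)c2B(OC)OC)ccc1Oc1ccc(-c2oc3cc(OC)cc(OCc4ccccc4)c3c(=O)c2B(OC)OC)cc1OCc1ccccc1
A1 | alternative 1 | methyl 3-benzyloxy-4-(4-{2-benzyloxy-3-[2,4-bis(benzyloxy)-6-(methoxymethoxy)phenyl]-1-hydroxy-3-oxopropyl}-2-methoxyphenoxy)benzoate (diastereomer mixture) | COC(=O)c1ccc(Oc2ccc(C(O)C(OCc3ccccc3)C(=O)c3c(OCOC)cc(OCc4ccccc4)cc3OCc3ccccc3)cc2OC)c(OCc2ccccc2)c1
A2 | alternative 1 | 1-[2,4-bis(benzyloxy)-6-(methoxymethoxy)phenyl]-2-diazoethanone | [N-]=[N+]=CC(=O)c1c(OCOC)cc(OCc2ccccc2)cc1OCc1ccccc1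
A3 | alternative 1 | methyl 3-benzyloxy-4-(4-formyl-2-methoxyphenoxy)benzoate | COC(=O)c1ccc(Oc2ccc(C=O)cc2OC)c(OCc2ccccc2)c1
A4 | alternative 1 | benzyl alcohol | OCc1ccccc1
A5 | alternative 2 | methyl 4-[4-(1,3-dioxolan-2-yl)-2-methoxyphenoxy]-3-(4,4,5,5-tetramethyl-1,3,2-dioxaborolan-2-yl)benzoate | COC(=O)c1ccc(Oc2ccc(C3OCCO3)cc2OC)c(B2OC(C)(C)C(C)(C)O2)c1
A6 | alternative 2 | methyl coumalate (methyl 2-oxo-2H-pyran-5-carboxylate) | COC(=O)c1ccc(=O)oc1
A7 | alternative 2 | 2-{[4-(1,3-dioxolan-2-yl)-2-methoxyphenoxy]ethynyl}-4,4,5,5-tetramethyl-1,3,2-dioxaborolane | COc1cc(C2OCCO2)ccc1OC#CB1OC(C)(C)C(C)(C)O1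
A8 | alternative 3 | tetra-O-benzyl target with free 5,7-hydroxyls on the new ring A | COc1cc(OCc2ccccc2)c2c(=O)c(OCc3ccccc3)c(-c3ccc(Oc4ccc(-c5oc6cc(O)cc(O)c6c(=O)c5OCc5ccccc5)cc4OC)c(OCc4ccccc4)c3)oc2c1
A9 | alternative 3 | methyl 4-{6-aryl-5-benzyloxy-4-oxo-4H-pyran-2-yl}-3-oxobutanoate, aryl being the 3-methoxy-4-aryloxyphenyl ring that carries the benzylated 7-methoxyflavonol half | COc1cc(OCc2ccccc2)c2c(=O)c(OCc3ccccc3)c(-c3ccc(Oc4ccc(-c5oc(CC(=O)CC(=O)OC)cc(=O)c5OCc5ccccc5)cc4OC)c(OCc4ccccc4)c3)oc2c1
A10 | alternative 3 | kojic acid (5-hydroxy-2-(hydroxymethyl)-4H-pyran-4-one) | OCc1cc(=O)c(O)co1
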